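**Strategy.** The flavonol is cut back to a chalcone, and ring A of that chalcone to a folded polyketide by disconnecting the C4a–C5 bond. The six ring A carbons (C4a, C5, C6, C7, C8, C8a), with oxygen on C5, C7 and C8a and prenyl on C6 and C8, then become the chain of a 4-hydroxy-3,5-diprenyl-2-pyrone carrying a 4-(methoxymethoxy)cinnamoylmethyl group at C6. In one operation Mg(OMe)2 unmasks this pyrone as a triketo ester and closes it by Claisen condensation to the fully substituted acylphloroglucinol chalcone. Both prenyl groups are already in place from enolate alkylations, so no arene regiochemistry arises. Oxidative closure of ring C and removal of the MOM groups finish the synthesis.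

Key step: step 8

Assumption: lithium, sodium and magnesium derivatives (enolates, chelated adducts) of numbered compounds count as forms of those compounds and carry no numbers of their own; every stereocentre that appears on the way is racemic and is removed before the target, which has none.

**Step 1**
Reactants: 1 methyl acetoacetate; 2 prenyl bromide (1-bromo-3-methylbut-2-ene)
Product: 3 methyl 7-methyl-3-oxooct-6-enoate
Conditions: NaH (1.1 equiv), THF, 0 °C; n-BuLi (1.05 equiv), 0 °C; 2 (1.0 equiv), 0 °C to rt; then aq. HCl
Reagents that add atoms: none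
Why: γ-Alkylation of the acetoacetate dianion, in which the terminal carbanion is far more nucleophilic than the stabilised α-carbon and alone is alkylated (SN2) by the allylic bromide.

**Step 2**
Reactants: 3 methyl 7-methyl-3-oxooct-6-enoate; 2 prenyl bromide
Product: 4 methyl 7-methyl-2-(3-methylbut-2-enyl)-3-oxooct-6-enoate (racemic)
Conditions: NaH (1.0 equiv), THF, 0 °C; 2 (1.0 equiv), 0 °C to rt
Reagents that add atoms: none
Why: Acetoacetic ester alkylation, in which the sodium enolate is C-alkylated by the soft allylic bromide and one equivalent of base and halide limits double alkylation; the new α-stereocentre forms racemic and is erased in step 4.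

**Step 3**
Reactants: 4 methyl 7-methyl-2-(3-methylbut-2-enyl)-3-oxooct-6-enoate; 5 N-methoxy-N-methylacetamide
Product: 6 methyl 2,4-bis(3-methylbut-2-enyl)-3,5-dioxohexanoate (mixture of diastereomers and enol forms)
Conditions: LiN(i-Pr)2 (2.2 equiv), THF, −78 to 0 °C; 5, −78 to 0 °C; then cold aq. HCl
Reagents that add atoms: none
Why: Acylation of a β-keto ester dianion at its γ-carbon by a Weinreb amide, whose lithium-chelated tetrahedral adduct does not collapse before work-up and so excludes double addition; the two epimerisable stereocentres form without control and both vanish in step 4.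

**Step 4**
Reactants: 6 methyl 2,4-bis(3-methylbut-2-enyl)-3,5-dioxohexanoate
Product: 7 4-hydroxy-6-methyl-3,5-bis(3-methylbut-2-enyl)pyran-2-one
Conditions: DBU (1.5 equiv), toluene, 80 °C; then aq. HCl wash
Reagents that add atoms: none
Why: Base-mediated lactonisation of a 3,5-diketo ester, in which the enolate oxygen of the C5 ketone attacks the ester and loss of methanol gives the 4-hydroxy-2-pyrone, a stable vinylogous acid that pulls the equilibrium over.

**Step 5**
Reactants: 8 4-hydroxybenzaldehyde
Product: 9 4-(methoxymethoxy)benzaldehyde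
Conditions: MOMCl (1.3 equiv), i-Pr2NEt (2 equiv), CH2Cl2, 0 °C to rt
Reagents that add atoms: chloromethyl methyl ether (MOMCl), COCCl
Why: Williamson-type O-alkylation of the phenol by the reactive α-chloro ether gives a MOM acetal that is inert to every base and nucleophile used later.

**Step 6**
Reactants: 9 4-(methoxymethoxy)benzaldehyde; 10 diethyl {2-[methoxy(methyl)amino]-2-oxoethyl}phosphonate
Product: 11 (E)-N-methoxy-3-[4-(methoxymethoxy)phenyl]-N-methylprop-2-enamide
Conditions: NaH (1.1 equiv), THF, 0 °C; 9, 0 °C to rt
Reagents that add atoms: none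
Why: Horner–Wadsworth–Emmons olefination with a stabilised phosphonate anion, which should give the E-alkene through the reversibly formed anti adduct.

**Step 7**
Reactants: 7 4-hydroxy-6-methyl-3,5-bis(3-methylbut-2-enyl)pyran-2-one; 11 (E)-N-methoxy-3-[4-(methoxymethoxy)phenyl]-N-methylprop-2-enamide
Product: 12 4-hydroxy-6-{(E)-4-[4-(methoxymethoxy)phenyl]-2-oxobut-3-enyl}-3,5-bis(3-methylbut-2-enyl)pyran-2-one
Conditions: LiN(i-Pr)2 (2.3 equiv), THF, −78 °C; 11 (1.0 equiv), −78 to −30 °C; then cold aq. HCl (pH 3)
Reagents that add atoms: none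
Why: Weinreb ketone synthesis with a pyrone dianion, in which the vinylogous C6 methyl group is the only site acidic enough for the second deprotonation after the 4-OH and the resulting dienolate carbon adds 1,2 to the amide, giving a chelated adduct that releases the enone only on work-up.

**Step 8**
Reactants: 12 4-hydroxy-6-{(E)-4-[4-(methoxymethoxy)phenyl]-2-oxobut-3-enyl}-3,5-bis(3-methylbut-2-enyl)pyran-2-one
Product: 14 (E)-2',4',6'-trihydroxy-4-(methoxymethoxy)-3',5'-diprenylchalcone, via methyl triketo ester 13 (not isolated)
Conditions: Mg(OMe)2 (6 equiv), MeOH, reflux, N2; then cold 1 M aq. HCl to pH 3; used at once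
Reagents that add atoms: none
Why: Methoxide adds to the lactone carbonyl and opens the pyrone to triketo ester 13, which the magnesium ion holds as a folded polyenolate chelate; the C4a carbanion, the only unsubstituted methylene and activated by both the C4 and C8a carbonyls, then attacks the ester carbonyl C5, methoxide leaves and the triketone enolises to the arene. The closest known reaction type is the Mg(OMe)2-mediated Claisen (Dieckmann-type) cyclisation of 6-(2-oxoalkyl)-4-hydroxy-2-pyrones and 3,5,7-triketo esters to acylphloroglucinols, the laboratory counterpart of chalcone synthase folding. Ring A closes in the 6-exo-trig mode, the attacked C5 carbonyl oxygen lying outside the forming ring. No stereocentre is created, and the two CH centres of 13 (C6 and C8) disappear on aromatisation. The step needs Claisen closure to win over aldol closure from C6 onto the C4 ketone and over retro-Claisen cleavage of the chain: the prenyl group on C6 makes the aldol adduct quaternary, unable to aromatise and therefore reversible, the same substituent keeps the β-keto ester less enolised and its carbonyl electrophilic, and the chelating magnesium keeps the ketones enolised and shielded from methoxide. Aromatisation makes the Claisen path the only irreversible one, while conjugate addition of methoxide or of the 2'-oxide to the E-enone is reversible under these conditions.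

**Step 9**
Reactants: 14 (E)-2',4',6'-trihydroxy-4-(methoxymethoxy)-3',5'-diprenylchalcone
Product: 15 (E)-2'-hydroxy-4,4',6'-tris(methoxymethoxy)-3',5'-diprenylchalcone
Conditions: MOMCl (2.3 equiv), i-Pr2NEt (3 equiv), CH2Cl2, 0 °C to rt
Reagents that add atoms: chloromethyl methyl ether (MOMCl), COCCl
Why: Phenol MOM etherification, in which the free 4'-OH and then one of the two equivalent ortho-OH groups react while the last OH is held back by its hydrogen bond to the carbonyl; this removes the electron-rich free phloroglucinol that would make the following alkaline oxidation sluggish and unselective.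

**Step 10**
Reactants: 15 (E)-2'-hydroxy-4,4',6'-tris(methoxymethoxy)-3',5'-diprenylchalcone
Product: 17 3-hydroxy-5,7-bis(methoxymethoxy)-2-[4-(methoxymethoxy)phenyl]-6,8-diprenylchromen-4-one, via trans-dihydroflavonol 16 (not isolated)
Conditions: 30% aq. H2O2 (excess), 2 M aq. NaOH, MeOH–THF, 0 °C to rt
Reagents that add atoms: hydrogen peroxide, OO
Why: Algar–Flynn–Oyamada reaction, in which hydroperoxide and the 2'-phenoxide add across the enone with 6-endo closure at the benzylic β-carbon to give trans-dihydroflavonol 16, which excess alkaline peroxide dehydrogenates to the flavonol; the nucleophilic oxidant leaves the electron-rich prenyl alkenes and the MOM acetals alone, and the two stereocentres of 16 are transient.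

**Step 11**
Reactants: 17 3-hydroxy-5,7-bis(methoxymethoxy)-2-[4-(methoxymethoxy)phenyl]-6,8-diprenylchromen-4-one
Product: 18 6,8-diprenylkaempferol
Conditions: 3 M aq. HCl, MeOH–THF, 40 °C; stopped at full conversion
Reagents that add atoms: none
Why: Acid-catalysed acetal exchange with methanol removes the three MOM groups as dimethoxymethane much faster than a protonated prenyl alkene is trapped by a neighbouring phenol, so dilute methanolic acid at moderate temperature should spare the ortho-prenyl phenols.

**Compound list**
1 | methyl acetoacetate | COC(=O)CC(C)=O | starting material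
2 | prenyl bromide (1-bromo-3-methylbut-2-ene) | CC(C)=CCBr | starting material
3 | methyl 7-methyl-3-oxooct-6-enoate | COC(=O)CC(=O)CCC=C(C)C | intermediate
4 | methyl 7-methyl-2-(3-methylbut-2-enyl)-3-oxooct-6-enoate (racemic) | COC(=O)C(CC=C(C)C)C(=O)CCC=C(C)C | intermediate
5 | N-methoxy-N-methylacetamide | CC(=O)N(C)OC | starting material
6 | methyl 2,4-bis(3-methylbut-2-enyl)-3,5-dioxohexanoate (diastereomer mixture) | COC(=O)C(CC=C(C)C)C(=O)C(CC=C(C)C)C(C)=O | intermediate
7 | 4-hydroxy-6-methyl-3,5-bis(3-methylbut-2-enyl)pyran-2-one | Cc1oc(=O)c(CC=C(C)C)c(O)c1CC=C(C)C | intermediate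
8 | 4-hydroxybenzaldehyde | O=Cc1ccc(O)cc1 | starting material
9 | 4-(methoxymethoxy)benzaldehyde | COCOc1ccc(C=O)cc1 | intermediate
10 | diethyl {2-[methoxy(methyl)amino]-2-oxoethyl}phosphonate | CCOP(=O)(CC(=O)N(C)OC)OCC | starting material
11 | (E)-N-methoxy-3-[4-(methoxymethoxy)phenyl]-N-methylprop-2-enamide | COCOc1ccc(/C=C/C(=O)N(C)OC)cc1 | intermediate
12 | 4-hydroxy-6-{(E)-4-[4-(methoxymethoxy)phenyl]-2-oxobut-3-enyl}-3,5-bis(3-methylbut-2-enyl)pyran-2-one | COCOc1ccc(/C=C/C(=O)Cc2oc(=O)c(CC=C(C)C)c(O)c2CC=C(C)C)cc1 | intermediate
13 | methyl (E)-9-[4-(methoxymethoxy)phenyl]-2,4-bis(3-methylbut-2-enyl)-3,5,7-trioxonon-8-enoate (diastereomer mixture, not isolated) | COC(=O)C(CC=C(C)C)C(=O)C(CC=C(C)C)C(=O)CC(=O)/C=C/c1ccc(OCOC)cc1 | intermediate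
14 | (E)-2',4',6'-trihydroxy-4-(methoxymethoxy)-3',5'-diprenylchalcone | COCOc1ccc(/C=C/C(=O)c2c(O)c(CC=C(C)C)c(O)c(CC=C(C)C)c2O)cc1 | intermediate
15 | (E)-2'-hydroxy-4,4',6'-tris(methoxymethoxy)-3',5'-diprenylchalcone | COCOc1ccc(/C=C/C(=O)c2c(O)c(CC=C(C)C)c(OCOC)c(CC=C(C)C)c2OCOC)cc1 | intermediate
16 | rac-(2R,3R)-3-hydroxy-5,7-bis(methoxymethoxy)-2-[4-(methoxymethoxy)phenyl]-6,8-diprenylchroman-4-one (trans, not isolated) | COCOc1ccc([C@@H]2[C@H](C(=O)c3c(OCOC)c(CC=C(C)C)c(OCOC)c(CC=C(C)C)c3O2)O)cc1 | intermediate
17 | 3-hydroxy-5,7-bis(methoxymethoxy)-2-[4-(methoxymethoxy)phenyl]-6,8-diprenylchromen-4-one | COCOc1ccc(-c2oc3c(CC=C(C)C)c(OCOC)c(CC=C(C)C)c(OCOC)c3c(=O)c2O)cc1 | intermediate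
18 | 6,8-diprenylkaempferol | CC(C)=CCc1c(O)c(CC=C(C)C)c2oc(-c3ccc(O)cc3)c(O)c(=O)c2c1O | target

**Step count.** Total: 11 steps. Longest linear sequence: 9 steps (1, 2, 3, 4, 7, 8, 9, 10, 11); steps 5 and 6 form the side branch.

**Steps most likely to fail**

Step 8. The 4-oxido-pyrone may resist methanolysis of its lactone. Methoxide may also cut the opened chain by retro-Claisen attack at the C7 ketone. On work-up the 2'-OH may add to the enone and close the flavanone. The fallback replaces polyketide folding by arene C-prenylation and aldol condensation; it sets out from 2 and 9 and comes back to the route at 15. Commercial 2,4,6-trihydroxyacetophenone is C-prenylated twice with 2 in cold aqueous KOH to give 1-[2,4,6-trihydroxy-3,5-bis(3-methylbut-2-enyl)phenyl]ethanone F1, which has to be separated from mono- and over-alkylated material. MOMCl and i-Pr2NEt should convert it into 1-[2-hydroxy-4,6-bis(methoxymethoxy)-3,5-bis(3-methylbut-2-enyl)phenyl]ethanone F2. Claisen–Schmidt condensation of F2 with 9 (KOH, EtOH, rt) should then give 15 directly.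

Step 10. The fully substituted ring A twists the aryl ketone out of conjugation, so the 2'-phenoxide may close 5-exo at the α-carbon and lead to the aurone, or hydroperoxide addition may stall. The fallback separates epoxidation from ring closure; it sets out from 15 and comes back at 18. The last phenol of 15 is capped (NaH, MOMCl, DMF) to give (E)-2',4,4',6'-tetrakis(methoxymethoxy)-3',5'-diprenylchalcone F3. Without a free 2'-OH, alkaline H2O2 can only epoxidise the enone, giving racemic trans-{3-[4-(methoxymethoxy)phenyl]oxiran-2-yl} 2,4,6-tris(methoxymethoxy)-3,5-diprenylphenyl ketone F4. Methanolic HCl then removes the four MOM groups, and the freed ortho-OH opens the epoxide at the benzylic carbon (6-endo, acid-assisted) to give racemic trans-6,8-diprenylaromadendrin F5. Air in dilute methanolic K2CO3 at rt should dehydrogenate F5 to 18.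

Step 7. The delocalised dianion may add to the β-carbon of the enamide instead of the carbonyl, or may be quenched by proton transfer before it is acylated. The fallback replaces acylation by aldol addition and oxidation; it sets out from 7 and 9 and comes back at 12. A Wittig reaction of 9 with Ph3P=CHCHO (toluene, 80 °C) gives (E)-3-[4-(methoxymethoxy)phenyl]prop-2-enal F6. The dilithium dianion of 7 (LiN(i-Pr)2, THF, −78 °C) should add 1,2 to the aldehyde to give racemic 4-hydroxy-6-{(E)-2-hydroxy-4-[4-(methoxymethoxy)phenyl]but-3-enyl}-3,5-bis(3-methylbut-2-enyl)pyran-2-one F7. MnO2 in CH2Cl2 then oxidises the allylic alcohol selectively to 12.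

**Further compounds**
F1 | step 8 | 1-[2,4,6-trihydroxy-3,5-bis(3-methylbut-2-enyl)phenyl]ethanone | CC(=O)c1c(O)c(CC=C(C)C)c(O)c(CC=C(C)C)c1O
F2 | step 8 | 1-[2-hydroxy-4,6-bis(methoxymethoxy)-3,5-bis(3-methylbut-2-enyl)phenyl]ethanone | CC(=O)c1c(O)c(CC=C(C)C)c(OCOC)c(CC=C(C)C)c1OCOC
F3 | step 10 | (E)-2',4,4',6'-tetrakis(methoxymethoxy)-3',5'-diprenylchalcone | COCOc1ccc(/C=C/C(=O)c2c(OCOC)c(CC=C(C)C)c(OCOC)c(CC=C(C)C)c2OCOC)cc1
F4 | step 10 | racemic trans-{3-[4-(methoxymethoxy)phenyl]oxiran-2-yl} 2,4,6-tris(methoxymethoxy)-3,5-diprenylphenyl ketone | COCOc1ccc([C@@H]2O[C@H]2C(=O)c3c(OCOC)c(CC=C(C)C)c(OCOC)c(CC=C(C)C)c3OCOC)cc1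
F5 | step 10 | racemic trans-6,8-diprenylaromadendrin (rac-(2R,3R)-3,5,7-trihydroxy-2-(4-hydroxyphenyl)-6,8-diprenylchroman-4-one) | Oc1ccc([C@@H]2[C@H](C(=O)c3c(O)c(CC=C(C)C)c(O)c(CC=C(C)C)c3O2)O)cc1
F6 | step 7 | (E)-3-[4-(methoxymethoxy)phenyl]prop-2-enal | COCOc1ccc(/C=C/C=O)cc1
F7 | step 7 | racemic 4-hydroxy-6-{(E)-2-hydroxy-4-[4-(methoxymethoxy)phenyl]but-3-enyl}-3,5-bis(3-methylbut-2-enyl)pyran-2-one | COCOc1ccc(/C=C/C(O)Cc2oc(=O)c(CC=C(C)C)c(O)c2CC=C(C)C)cc1
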